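## Numbering and conventions

Unit 1 is the flavanone with rings A (C4a, C5–C8, C8a), C (O1, C2, C3, C4) and B (C1'–C6'). Unit 2 is the flavanone with rings D (C4a''–C8a''), F (O1'', C2'', C3'', C4'') and E (C1'''–C6'''). The ether oxygen joins C4' of ring B to C6'' of ring D. Reading the SMILES by CIP rules gives 2S and 2''S: the target is (2S,2''S)-2,3,2'',3''-tetrahydrohinokiflavone.

## The problem

- **The ether.** Two naringenin units are joined by one diaryl ether oxygen between C4' (ring B) and C6'' (ring D). C6'' lies between the oxygen-bearing carbons C5'' and C7'' of an electron-rich ring, the worst position for an aryl–oxygen coupling.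
- **Regiochemistry.** The ether must sit at C6'' and not at the near-equivalent C8''.
- **Stereocentres.** C2 and C2'' are separated by ring B, the ether oxygen and ring D. Neither can control the other, so each must be set by a reagent.
- **Lability.** Both stereocentres are benzylic ether carbons β to a ketone. Base deprotonates C3 (or C3''), expels O1 (or O1'') and opens the pyranone to a 2'-hydroxychalcone that recloses without memory. In unit 2 the chalcone can also reclose on O5'', which scrambles the 6/8 linkage (Wessely–Moser-type).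
- **Functional groups.** Five free phenols, two of them in oxidisable phloroglucinol-type rings, rule out hot base, strong Lewis acids and oxidants once the stereocentres exist.
- **Enabling feature 1.** C2 and C2'' are each the β-carbon of a flat benzo-γ-pyrone (O1–C2=C3–C4=O) once the C2–C1' or C2''–C1''' bond is cut. Ring B is bonded to C2 through C1' and to the ether oxygen through C4', so it can be delivered to C2 as an aryl nucleophile that already carries all of unit 2.
- **Enabling feature 2.** Ring D without its acyl carbon has a mirror plane through C6'' and C8a'', so the 6/8 question can be removed by symmetry.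

## Retrosynthesis

**18 ⇒ 17.** Five O–CH2OCH3 bonds are cut. Methoxymethyl ethers are chosen over methyl ethers (BBr3 could ionise the benzylic C2–O1 bond) and over benzyl ethers (hydrogenolysis can cleave the same bond). The forward step needs only dilute acid, which does not form the C3 enolate that triggers ring opening.

**17 ⇒ 14 + 16 (key disconnection).** The C2–C1' bond is cut, not O1–C2 (the chalcone cut) and not the ether (the late-coupling cut). This splits the molecule into the flat chromone 16 and the arylboronic acid 14, which holds unit 2 complete. The forward reaction must add the aryl group of 14 to C2 of 16 with catalyst-controlled face selectivity and without base. Both stereocentres then come from the same catalyst in two separate events; the minor enantiomer of either event ends up mostly in the diastereomer, which raises the enantiomeric purity of the (2S,2''S) product.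

**14 ⇒ 12 ⇒ 10 + 11.** The C–B bond of 14 is traced to the C–Br bond of 12. In 12 the C2''–C1''' bond is cut by the same logic, giving chromone 10 and the simple boronic acid 11. Boron is introduced only after C2'' is set, because a chromone that carried a boronic acid would add to itself. The bromide is silent under rhodium catalysis.

**10 ⇒ 9 ⇒ 8.** The two methoxymethyl groups on O5'' and O7'' are traced to methyl ethers. The exchange is placed at the chromone stage, where no stereocentre exists and BBr3 is harmless.

**8 ⇒ 6 ⇒ 5.** Ring F is opened at O1''–C2'' and C2''–C3'' (C2'' is one carbon from a formamide acetal), then the C4''–C4a'' bond is cut. Phenol 5 has a mirror plane through C6'' and C8a'': its two ortho positions are equivalent, so acylation can give only 6. Its single free hydroxyl is para to the aryloxy group, so ring F can close only on O1''. An 8-aryloxy isomer cannot form.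

**5 ⇒ 3 ⇒ 1 + 2.** O1'' is traced to the aldehyde carbon of 3 (Baeyer–Villiger oxidation). The ether O–C4' bond is then cut to syringaldehyde 1 and the diaryliodonium salt 2. The hindered ether is thus made first, on a purchased phenol whose hydroxyl already sits between two methoxy groups. A diaryliodonium salt is used because the bromophenyl group has no activating group for SNAr and the bromine is needed later.

**16 ⇒ 15.** Two O–CH2OCH3 bonds are cut, back to the purchasable 5,7-dihydroxychromone 15.

## Roads not taken

Alternative 1: The most obvious cut is the ether bond C6''–O between two complete, protected flavanone halves: the 6-iodoflavanone A1 and the phenol A2. The forward key step would be a copper-catalysed Ullmann coupling to 17.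
- An aryl iodide with two ortho alkoxy groups on an electron-rich ring is the poorest class of partner for copper C–O coupling.
- The hot carbonate or phosphate that it needs deprotonates C3 and C3'', opening both pyranones and losing both stereocentres.
- Iodination of ring D must be steered to C6'' over C8''.
- The chosen plan makes the ether on a simple phenol before any stereocentre exists.

Alternative 2: Cut both O1–C2 bonds. The keto-aldehyde A3 would be condensed twice (Claisen–Schmidt) to the bichalcone A4, and the forward key step would be a double enantioselective intramolecular oxa-Michael addition.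
- A3 carries both an aldehyde and a methyl ketone and would condense with itself.
- The 2',6'-dioxygenated chalcones of A4 cyclise without catalyst, giving a racemic background reaction, and the chalcone/flavanone equilibrium stays open.
- Ring F can close on either ortho oxygen of ring D, giving 6- and 8-aryloxy isomers.
- The chosen plan has O1–C2 and O1''–C2'' in place from the start and makes no chalcone.

Alternative 3: Keep both C2–aryl bonds and remove the C2–H and C2''–H hydrogens, giving the biflavone A5. The forward key step would be a double asymmetric conjugate reduction.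
- A5 is no simpler than the target: it needs the same ether and regiochemistry solution plus two flavone syntheses.
- 5,7-Dialkoxyflavones are doubly vinylogous carbonates and poor hydride acceptors.
- Over-reduction of C4=O would call for reoxidation, adding steps.
- The chosen plan creates each stereocentre in a C–C bond formation that also builds the skeleton.

Key step: step 10

## Remarks before the steps

- Remark: (S)-MeO-F12-BIPHEP is (S)-2,2'-bis[bis(3,4,5-trifluorophenyl)phosphino]-6,6'-dimethoxy-1,1'-biphenyl. The (S) antipode is assigned by analogy with cyclohexenone (see step 10); if chromones show the opposite sense, the (R) antipode is used in steps 7 and 10.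
- Remark: compounds 1, 2, 11 and 15 are taken as purchasable.

## Steps

Step 1
Reactants: 1 syringaldehyde (4-hydroxy-3,5-dimethoxybenzaldehyde); 2 bis(4-bromophenyl)iodonium trifluoromethanesulfonate
Product: 3 4-(4-bromophenoxy)-3,5-dimethoxybenzaldehyde
Conditions: t-BuOK, THF, 0 to 40 °C
Reagents that add atoms: none
Why: Metal-free O-arylation of a phenoxide with a diaryliodonium salt (ligand exchange at trivalent iodine, then ligand coupling), a reaction type that tolerates 2,6-disubstituted phenols near room temperature; the symmetric salt can transfer only the 4-bromophenyl group.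

Step 2
Reactants: 3 4-(4-bromophenoxy)-3,5-dimethoxybenzaldehyde
Product: 5 4-(4-bromophenoxy)-3,5-dimethoxyphenol, via aryl formate 4 (not isolated)
Conditions: mCPBA, CH2Cl2, 0 °C to rt; then K2CO3 (0.2 equiv), MeOH, rt
Reagents that add atoms: 3-chloroperbenzoic acid (mCPBA), O=C(OO)c1cccc(Cl)c1
Why: Baeyer–Villiger (Dakin-type) oxidation of an electron-rich benzaldehyde: the para-aryloxy-substituted aryl group migrates to oxygen in the Criegee intermediate and methanolysis of the formate frees the phenol; the aldehyde carbon of 1 thereby marks the position of O1''.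

Step 3
Reactants: 5 4-(4-bromophenoxy)-3,5-dimethoxyphenol
Product: 6 1-[3-(4-bromophenoxy)-6-hydroxy-2,4-dimethoxyphenyl]ethan-1-one
Conditions: AcOH, BF3·OEt2, 90 °C; then aq. NaOAc
Reagents that add atoms: acetic acid, CC(=O)O
Why: Fries-type ortho-acylation of a polyalkoxyphenol; the two positions ortho to the hydroxyl are related by the mirror plane of 5, so only one ketone can form, and the bromophenoxy ring is far less activated.

Step 4
Reactants: 6 1-[3-(4-bromophenoxy)-6-hydroxy-2,4-dimethoxyphenyl]ethan-1-one
Product: 8 6-(4-bromophenoxy)-5,7-dimethoxy-4H-chromen-4-one, via enaminone 7 (not isolated)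
Conditions: Me2NCH(OMe)2, toluene, 100 °C; then conc. HCl, CH2Cl2, rt
Reagents that add atoms: N,N-dimethylformamide dimethyl acetal, COC(OC)N(C)C
Why: Standard enaminone route to chromones: condensation at the acetyl methyl group, then acid-promoted addition–elimination by the only ortho hydroxyl (6-endo closure of ring F, loss of dimethylamine), which fixes the aryloxy group at C6''.

Step 5
Reactants: 8 6-(4-bromophenoxy)-5,7-dimethoxy-4H-chromen-4-one
Product: 9 6-(4-bromophenoxy)-5,7-dihydroxy-4H-chromen-4-one
Conditions: BBr3, CH2Cl2, −78 °C to rt; then H2O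
Reagents that add atoms: none
Why: Lewis-acid cleavage of aryl methyl ethers (O→B coordination, bromide attack on CH3); chromone, diaryl ether and aryl bromide are inert, and the step is placed before any stereocentre exists.

Step 6
Reactants: 9 6-(4-bromophenoxy)-5,7-dihydroxy-4H-chromen-4-one
Product: 10 6-(4-bromophenoxy)-5,7-bis(methoxymethoxy)-4H-chromen-4-one
Conditions: NaH, MOMCl, DMF, 0 °C to rt
Reagents that add atoms: chloromethyl methyl ether (MOMCl), COCCl
Why: Williamson-type O-alkylation of both phenoxides; NaH is used because the chelated 5-hydroxyl does not react under amine-base conditions.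

Step 7
Reactants: 10 6-(4-bromophenoxy)-5,7-bis(methoxymethoxy)-4H-chromen-4-one; 11 [4-(methoxymethoxy)phenyl]boronic acid
Product: 12 (2S)-6-(4-bromophenoxy)-5,7-bis(methoxymethoxy)-2-[4-(methoxymethoxy)phenyl]-2,3-dihydro-4H-chromen-4-one
Conditions: [Rh(OH)(cod)]2 (3 mol%), (S)-MeO-F12-BIPHEP, toluene/H2O, 30 °C
Reagents that add atoms: none
Why: Rhodium-catalysed asymmetric 1,4-addition of an arylboronic acid to a chromone (Hayashi–Miyaura reaction), known for 5,7-dioxygenated chromones; C2'' is set 2S by the chiral bisphosphine (face argument as in step 10), no base is present, and the aryl bromide does not react with monovalent rhodium under these conditions.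

Step 8
Reactants: 12 (2S)-6-(4-bromophenoxy)-5,7-bis(methoxymethoxy)-2-[4-(methoxymethoxy)phenyl]-2,3-dihydro-4H-chromen-4-one
Product: 14 [4-({(2S)-5,7-bis(methoxymethoxy)-2-[4-(methoxymethoxy)phenyl]-4-oxo-3,4-dihydro-2H-chromen-6-yl}oxy)phenyl]boronic acid, via pinacol boronate 13 (not isolated)
Conditions: B2pin2, PdCl2(dppf) (3 mol%), KOAc, 1,4-dioxane, 80 °C; then NaIO4, NH4OAc, acetone/H2O, rt
Reagents that add atoms: bis(pinacolato)diboron, CC1(C)OB(OC1(C)C)B1OC(C)(C)C(C)(C)O1; water, O
Why: Miyaura borylation (oxidative addition of zerovalent palladium into C–Br, acetate-assisted boryl transfer), then buffered periodate cleavage of the pinacol ester to the free boronic acid; KOAc suspended in aprotic dioxane is too weak a base to deprotonate C3'', so C2'' should keep its configuration.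

Step 9
Reactants: 15 5,7-dihydroxy-4H-chromen-4-one
Product: 16 5,7-bis(methoxymethoxy)-4H-chromen-4-one
Conditions: NaH, MOMCl, DMF, 0 °C to rt
Reagents that add atoms: chloromethyl methyl ether (MOMCl), COCCl
Why: Same Williamson-type protection as step 6; both phenols must be capped so that no phenoxide makes the chromone electron-rich or protonates the aryl–rhodium species.

Step 10
Reactants: 14 [4-({(2S)-5,7-bis(methoxymethoxy)-2-[4-(methoxymethoxy)phenyl]-4-oxo-3,4-dihydro-2H-chromen-6-yl}oxy)phenyl]boronic acid; 16 5,7-bis(methoxymethoxy)-4H-chromen-4-one (3 equiv)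
Product: 17 (2S)-2-[4-({(2S)-5,7-bis(methoxymethoxy)-2-[4-(methoxymethoxy)phenyl]-4-oxo-3,4-dihydro-2H-chromen-6-yl}oxy)phenyl]-5,7-bis(methoxymethoxy)-2,3-dihydro-4H-chromen-4-one
Conditions: [Rh(OH)(cod)]2 (5 mol%), (S)-MeO-F12-BIPHEP, toluene/H2O, 30 °C
Reagents that add atoms: none
Why: Transmetalation of 14 to the hydroxo complex of monovalent rhodium gives a C1'–Rh species; the C2=C3 bond of 16 coordinates and inserts syn with the aryl group going to C2, and water protonates the oxa-π-allyl rhodium enolate at C3, returning Rh–OH. The closest known reaction type is the rhodium–bisphosphine-catalysed asymmetric 1,4-addition of arylboronic acids to 4H-chromen-4-ones (Hayashi–Miyaura reaction), which is established for 5,7-dioxygenated chromones. The step closes no ring; it forms the C2–C1' bond that joins the two halves. C2 is set by the ligand alone: an (S)-biaryl bisphosphine exposes the enone face that gives (S)-3-arylcyclohexanones from cyclohexenone, and for a chromone, with O1 in the place of C4 of cyclohexenone, that face corresponds to 2S. C2'' lies beyond ring D, the ether oxygen and ring B, so it cannot bias the insertion, and it is not at risk because no base is present to deprotonate C3''. The step needs 1,4- over 1,2-addition and insertion over protodeboronation: C4=O of 16 and of the product is shielded by the peri 5-methoxymethoxy group, the electron-poor ligand speeds up insertion, and 16 is used in excess. Opening of ring C by β-oxygen elimination from the rhodium enolate should be outrun by protonolysis in the aqueous medium.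

Step 11
Reactants: 17 (2S)-2-[4-({(2S)-5,7-bis(methoxymethoxy)-2-[4-(methoxymethoxy)phenyl]-4-oxo-3,4-dihydro-2H-chromen-6-yl}oxy)phenyl]-5,7-bis(methoxymethoxy)-2,3-dihydro-4H-chromen-4-one
Product: 18 (2S)-5,7-dihydroxy-2-[4-({(2S)-5,7-dihydroxy-2-(4-hydroxyphenyl)-4-oxo-3,4-dihydro-2H-chromen-6-yl}oxy)phenyl]-2,3-dihydro-4H-chromen-4-one (CNP0184214.1)
Conditions: 3 M aq. HCl, MeOH, 50 °C
Reagents that add atoms: none
Why: Acid-catalysed methanolysis of five aryl methoxymethyl acetals; acid does not form the C3 or C3'' enolate that opens the pyranone rings, so both stereocentres should be kept, and the diaryl ether is inert.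

## Compound list

1 | syringaldehyde (4-hydroxy-3,5-dimethoxybenzaldehyde) | COc1cc(C=O)cc(OC)c1O | starting material
2 | bis(4-bromophenyl)iodonium trifluoromethanesulfonate | Brc1ccc(cc1)[I+]c1ccc(Br)cc1.[O-]S(=O)(=O)C(F)(F)F | starting material
3 | 4-(4-bromophenoxy)-3,5-dimethoxybenzaldehyde | COc1cc(C=O)cc(OC)c1Oc1ccc(Br)cc1 | intermediate
4 | 4-(4-bromophenoxy)-3,5-dimethoxyphenyl formate | COc1cc(OC=O)cc(OC)c1Oc1ccc(Br)cc1 | intermediate
5 | 4-(4-bromophenoxy)-3,5-dimethoxyphenol | COc1cc(O)cc(OC)c1Oc1ccc(Br)cc1 | intermediate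
6 | 1-[3-(4-bromophenoxy)-6-hydroxy-2,4-dimethoxyphenyl]ethan-1-one | CC(=O)c1c(O)cc(OC)c(Oc2ccc(Br)cc2)c1OC | intermediate
7 | (2E)-1-[3-(4-bromophenoxy)-6-hydroxy-2,4-dimethoxyphenyl]-3-(dimethylamino)prop-2-en-1-one | CN(C)/C=C/C(=O)c1c(O)cc(OC)c(Oc2ccc(Br)cc2)c1OC | intermediate
8 | 6-(4-bromophenoxy)-5,7-dimethoxy-4H-chromen-4-one | COc1cc2occc(=O)c2c(OC)c1Oc1ccc(Br)cc1 | intermediate
9 | 6-(4-bromophenoxy)-5,7-dihydroxy-4H-chromen-4-one | Oc1cc2occc(=O)c2c(O)c1Oc1ccc(Br)cc1 | intermediate
10 | 6-(4-bromophenoxy)-5,7-bis(methoxymethoxy)-4H-chromen-4-one | COCOc1cc2occc(=O)c2c(OCOC)c1Oc1ccc(Br)cc1 | intermediate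
11 | [4-(methoxymethoxy)phenyl]boronic acid | COCOc1ccc(cc1)B(O)O | starting material
12 | (2S)-6-(4-bromophenoxy)-5,7-bis(methoxymethoxy)-2-[4-(methoxymethoxy)phenyl]-2,3-dihydro-4H-chromen-4-one | COCOc1ccc(cc1)[C@@H]1CC(=O)c2c(OCOC)c(Oc3ccc(Br)cc3)c(OCOC)cc2O1 | intermediate
13 | (2S)-5,7-bis(methoxymethoxy)-2-[4-(methoxymethoxy)phenyl]-6-[4-(4,4,5,5-tetramethyl-1,3,2-dioxaborolan-2-yl)phenoxy]-2,3-dihydro-4H-chromen-4-one | COCOc1ccc(cc1)[C@@H]1CC(=O)c2c(OCOC)c(Oc3ccc(cc3)B3OC(C)(C)C(C)(C)O3)c(OCOC)cc2O1 | intermediate
14 | [4-({(2S)-5,7-bis(methoxymethoxy)-2-[4-(methoxymethoxy)phenyl]-4-oxo-3,4-dihydro-2H-chromen-6-yl}oxy)phenyl]boronic acid | COCOc1ccc(cc1)[C@@H]1CC(=O)c2c(OCOC)c(Oc3ccc(cc3)B(O)O)c(OCOC)cc2O1 | intermediate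
15 | 5,7-dihydroxy-4H-chromen-4-one | O=c1ccoc2cc(O)cc(O)c12 | starting material
16 | 5,7-bis(methoxymethoxy)-4H-chromen-4-one | COCOc1cc(OCOC)c2c(c1)occc2=O | intermediate
17 | (2S)-2-[4-({(2S)-5,7-bis(methoxymethoxy)-2-[4-(methoxymethoxy)phenyl]-4-oxo-3,4-dihydro-2H-chromen-6-yl}oxy)phenyl]-5,7-bis(methoxymethoxy)-2,3-dihydro-4H-chromen-4-one | O=C1C[C@@H](c2ccc(Oc3c(OCOC)cc4c(c3OCOC)C(=O)C[C@@H](c3ccc(OCOC)cc3)O4)cc2)Oc2cc(OCOC)cc(OCOC)c21 | intermediate
18 | (2S)-5,7-dihydroxy-2-[4-({(2S)-5,7-dihydroxy-2-(4-hydroxyphenyl)-4-oxo-3,4-dihydro-2H-chromen-6-yl}oxy)phenyl]-2,3-dihydro-4H-chromen-4-one (CNP0184214.1) | O=C1C[C@@H](c2ccc(Oc3c(O)cc4c(c3O)C(=O)C[C@@H](c3ccc(O)cc3)O4)cc2)Oc2cc(O)cc(O)c21 | target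

## Step count and least certain steps

Total steps: 11. Longest linear sequence: 10 (steps 1–8, 10, 11); step 9 is a one-step side branch.

**Step 10 (key step).**
- What may go wrong: protodeboronation of the valuable boronic acid 14 may outpace insertion, because 16 is a weak, electron-rich acceptor. β-Oxygen elimination from the rhodium enolate would open ring C to a chalcone that recloses without control. Aryl 1,2-addition to a C4 ketone may compete.
- Fallback (sets out from 10, comes back at 17): the order of the two additions is inverted, so that the union uses a robust, achiral boronic acid and C2'' is set last.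
  - Bromide 10 is borylated directly (B2(OH)4, Pd(OAc)2, XPhos, KOAc, EtOH, 80 °C) to (4-{[5,7-bis(methoxymethoxy)-4-oxo-4H-chromen-6-yl]oxy}phenyl)boronic acid F1.
  - F1 is added slowly to an excess of 16 under the conditions of step 10, to keep self-addition down. This gives (2S)-2-(4-{[5,7-bis(methoxymethoxy)-4-oxo-4H-chromen-6-yl]oxy}phenyl)-5,7-bis(methoxymethoxy)-2,3-dihydro-4H-chromen-4-one F2.
  - The remaining chromone of F2 then takes up 11 under the conditions of step 7 to give 17.

**Step 8.**
- What may go wrong: acetate-mediated deprotonation at C3'' at 80 °C would open ring F and erode the configuration at C2''. Hydrodebromination may also compete with borylation.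
- Fallback (sets out from 10, comes back at 14): boron is installed before the stereocentre and masked.
  - Bromide 10 is borylated to the boronic acid F1 of the fallback above.
  - F1 is condensed with N-methyliminodiacetic acid (toluene/DMSO, Dean–Stark) to 6-[4-(6-methyl-4,8-dioxo-1,3,6,2-dioxazaborocan-2-yl)phenoxy]-5,7-bis(methoxymethoxy)-4H-chromen-4-one F3. Its tetracoordinate boron does not transmetalate.
  - Addition of 11 as in step 7 gives (2S)-6-[4-(6-methyl-4,8-dioxo-1,3,6,2-dioxazaborocan-2-yl)phenoxy]-5,7-bis(methoxymethoxy)-2-[4-(methoxymethoxy)phenyl]-2,3-dihydro-4H-chromen-4-one F4.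
  - Aqueous NaHCO3/MeOH at rt releases 14.

**Step 7.**
- What may go wrong: facial discrimination may be insufficient on a chromone whose C5''–C7'' edge is crowded, and the same β-oxygen elimination as in step 10 may occur.
- Fallback (sets out from 10, comes back at 12): resolution replaces induction.
  - Addition of 11 to 10 with [Rh(OH)(cod)]2 alone gives racemic 6-(4-bromophenoxy)-5,7-bis(methoxymethoxy)-2-[4-(methoxymethoxy)phenyl]-2,3-dihydro-4H-chromen-4-one F5.
  - Kinetic resolution by asymmetric transfer hydrogenation (RuCl[(R,R)-TsDPEN](p-cymene), HCO2H/Et3N) should reduce the (2R) enantiomer to (2R,4R)-6-(4-bromophenoxy)-5,7-bis(methoxymethoxy)-2-[4-(methoxymethoxy)phenyl]-3,4-dihydro-2H-chromen-4-ol F6.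
  - The (2S) ketone 12 is left and separated by chromatography.

**Step 1.**
- What may go wrong: ligand coupling may be slow for a phenoxide that is both stabilised by the para aldehyde and flanked by two methoxy groups, letting decomposition of the iodonium salt compete.
- Fallback (sets out from 1, comes back at 3): the ether is made by SNAr and the bromine installed afterwards.
  - The phenoxide of 1 with 1-fluoro-4-nitrobenzene (K2CO3, DMF, 100 °C) gives 3,5-dimethoxy-4-(4-nitrophenoxy)benzaldehyde F7.
  - Reduction (iron powder, NH4Cl, aq. EtOH) gives 4-(4-aminophenoxy)-3,5-dimethoxybenzaldehyde F8, used at once to forestall imine formation.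
  - Sandmeyer bromination (t-BuONO, CuBr2, MeCN) gives 3.

## Further compounds

F1 | step 10 | (4-{[5,7-bis(methoxymethoxy)-4-oxo-4H-chromen-6-yl]oxy}phenyl)boronic acid | COCOc1cc2occc(=O)c2c(OCOC)c1Oc1ccc(cc1)B(O)O
F2 | step 10 | (2S)-2-(4-{[5,7-bis(methoxymethoxy)-4-oxo-4H-chromen-6-yl]oxy}phenyl)-5,7-bis(methoxymethoxy)-2,3-dihydro-4H-chromen-4-one | O=C1C[C@@H](c2ccc(Oc3c(OCOC)cc4occc(=O)c4c3OCOC)cc2)Oc2cc(OCOC)cc(OCOC)c21
F3 | step 8 | 6-[4-(6-methyl-4,8-dioxo-1,3,6,2-dioxazaborocan-2-yl)phenoxy]-5,7-bis(methoxymethoxy)-4H-chromen-4-one | COCOc1cc2occc(=O)c2c(OCOC)c1Oc1ccc(cc1)B1OC(=O)CN(C)CC(=O)O1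
F4 | step 8 | (2S)-6-[4-(6-methyl-4,8-dioxo-1,3,6,2-dioxazaborocan-2-yl)phenoxy]-5,7-bis(methoxymethoxy)-2-[4-(methoxymethoxy)phenyl]-2,3-dihydro-4H-chromen-4-one | COCOc1ccc(cc1)[C@@H]1CC(=O)c2c(OCOC)c(Oc3ccc(cc3)B3OC(=O)CN(C)CC(=O)O3)c(OCOC)cc2O1
F5 | step 7 | racemic 6-(4-bromophenoxy)-5,7-bis(methoxymethoxy)-2-[4-(methoxymethoxy)phenyl]-2,3-dihydro-4H-chromen-4-one | COCOc1ccc(cc1)C1CC(=O)c2c(OCOC)c(Oc3ccc(Br)cc3)c(OCOC)cc2O1
F6 | step 7 | (2R,4R)-6-(4-bromophenoxy)-5,7-bis(methoxymethoxy)-2-[4-(methoxymethoxy)phenyl]-3,4-dihydro-2H-chromen-4-ol | COCOc1ccc(cc1)[C@H]1C[C@@H](O)c2c(OCOC)c(Oc3ccc(Br)cc3)c(OCOC)cc2O1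
F7 | step 1 | 3,5-dimethoxy-4-(4-nitrophenoxy)benzaldehyde | COc1cc(C=O)cc(OC)c1Oc1ccc(cc1)[N+](=O)[O-]
F8 | step 1 | 4-(4-aminophenoxy)-3,5-dimethoxybenzaldehyde | COc1cc(C=O)cc(OC)c1Oc1ccc(N)cc1
A1 | alternative 1 | (2S)-6-iodo-5,7-bis(methoxymethoxy)-2-[4-(methoxymethoxy)phenyl]-2,3-dihydro-4H-chromen-4-one | COCOc1ccc(cc1)[C@@H]1CC(=O)c2c(OCOC)c(I)c(OCOC)cc2O1
A2 | alternative 1 | (2S)-2-(4-hydroxyphenyl)-5,7-bis(methoxymethoxy)-2,3-dihydro-4H-chromen-4-one | Oc1ccc(cc1)[C@@H]1CC(=O)c2c(OCOC)cc(OCOC)cc2O1
A3 | alternative 2 | 4-(3-acetyl-2,4,6-trihydroxyphenoxy)benzaldehyde | CC(=O)c1c(O)cc(O)c(Oc2ccc(C=O)cc2)c1O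
A4 | alternative 2 | (2E)-3-(4-{2,4,6-trihydroxy-3-[(2E)-3-(4-hydroxyphenyl)prop-2-enoyl]phenoxy}phenyl)-1-(2,4,6-trihydroxyphenyl)prop-2-en-1-one | O=C(/C=C/c1ccc(Oc2c(O)cc(O)c(C(=O)/C=C/c3ccc(O)cc3)c2O)cc1)c1c(O)cc(O)cc1O
A5 | alternative 3 | 2-[4-({5,7-bis(methoxymethoxy)-2-[4-(methoxymethoxy)phenyl]-4-oxo-4H-chromen-6-yl}oxy)phenyl]-5,7-bis(methoxymethoxy)-4H-chromen-4-one | O=c1cc(-c2ccc(Oc3c(OCOC)cc4oc(-c5ccc(OCOC)cc5)cc(=O)c4c3OCOC)cc2)oc2cc(OCOC)cc(OCOC)c12
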